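**Retrosynthetic overview**

1. Numbering used: ring C15(OAc)–C1H2–C2(Me)–C3(OBz)–C4(enal arm); chain C14(OAc)–C13(Me)–C12=C11–C10(Me)2–C9(=O)–C8. The enal comes from cross-metathesis of a C4 vinyl group with methacrolein; the benzoate and the C14 acetate from late acylations.
2. The C13–C14 bond and both of its stereocentres come from a chromium-catalysed reductive coupling of diene 19 with the α-acetoxy aldehyde 15 (proposed new method).
3. The tertiary C15 acetate comes from Baeyer–Villiger oxidation of a 1-acetylcyclopentane (retention).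
4. The cyclopentane comes from a semipinacol (halohydrin) ring contraction of a 2-chloro-1-methylcyclohexanol alkoxide, assembled by a vinyl cuprate/formaldehyde three-component coupling on a 2-chloro-4-silyloxy-5-methylcyclohexenone.
5. Ring order: the only carbocycle is bought as the six-membered ring of 1 and contracted to the five-membered ring in step 6; no other ring is formed.

Assumption: (S)-5-methylcyclohex-2-en-1-one (1) is purchased as the single enantiomer, and the Grignard reagents 7 and 16 as commercial THF solutions.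

**Route**

Step 1
Reactants: 1 (S)-5-methylcyclohex-2-en-1-one
Product: 2 (R)-5-methylcyclohex-3-en-1-one
Conditions: KOtBu (1.5 equiv), tBuOH–THF, 0 °C; inverse quench into AcOH–H2O, 0 °C
Reagents that add atoms: none
Why: Thermodynamic γ-deprotonation gives the extended potassium dienolate, whose kinetic α-protonation (deconjugative protonation of a dienolate) delivers the β,γ-enone without touching the methyl-bearing stereocentre.

Step 2
Reactants: 2 (R)-5-methylcyclohex-3-en-1-one
Product: 4 (4S,5R)-4-hydroxy-5-methylcyclohex-2-en-1-one, via epoxy ketone 3 (not isolated)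
Conditions: mCPBA, CH2Cl2, 0 °C; NaHCO3 wash; Et3N (20 mol %), CH2Cl2, rt
Reagents that add atoms: 3-chloroperbenzoic acid, O=C(OO)c1cccc(Cl)c1
Why: Prilezhaev epoxidation takes place on the alkene face anti to the adjacent methyl group and the base then opens the β,γ-epoxy ketone by α-deprotonation/E1cB epoxide opening, so the new carbinol (future C3–O) is set trans to the methyl.

Step 3
Reactants: 4 (4S,5R)-4-hydroxy-5-methylcyclohex-2-en-1-one
Product: 5 (4S,5R)-4-[(tert-butyldimethylsilyl)oxy]-5-methylcyclohex-2-en-1-one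
Conditions: TBSCl, imidazole, DMF, rt
Reagents that add atoms: tert-butyldimethylsilyl chloride, CC(C)(C)[Si](C)(C)Cl
Why: Standard imidazole-mediated O-silylation (silyl ether protection) of the secondary allylic alcohol.

Step 4
Reactants: 5 (4S,5R)-4-[(tert-butyldimethylsilyl)oxy]-5-methylcyclohex-2-en-1-one
Product: 6 (4S,5R)-4-[(tert-butyldimethylsilyl)oxy]-2-chloro-5-methylcyclohex-2-en-1-one
Conditions: PhICl2, pyridine, CH2Cl2, 0 °C → rt
Reagents that add atoms: iodobenzene dichloride, ClI(Cl)c1ccccc1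
Why: Chlorine transfer to the enone C=C followed by pyridine-mediated dehydrochlorination (α-halogenation of an enone by addition–elimination) gives the 2-chloro enone without affecting either stereocentre.

Step 5
Reactants: 6 (4S,5R)-4-[(tert-butyldimethylsilyl)oxy]-2-chloro-5-methylcyclohex-2-en-1-one; 7 vinylmagnesium bromide; 8 formaldehyde (monomeric gas from cracked paraformaldehyde)
Product: 11 (2R,3S,4S,5R)-4-[(tert-butyldimethylsilyl)oxy]-2-chloro-5-methyl-2-{[(triethylsilyl)oxy]methyl}-3-vinylcyclohexan-1-one, via magnesium enolate 9 (not isolated), via magnesium aldolate 10 (not isolated)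
Conditions: CH2=CHMgBr, CuBr·SMe2 (10 mol %), THF, −78 °C; CH2O (g), −78 °C; Et3SiCl, DMAP (cat.), −78 → −20 °C
Reagents that add atoms: chlorotriethylsilane, CC[Si](Cl)(CC)CC
Why: Copper-catalysed conjugate addition of the vinyl group occurs by axial attack trans to the C5 methyl (cis to the equatorial silyloxy group), the resulting α-chloro magnesium enolate is hydroxymethylated by formaldehyde (aldol) on the face anti to the new vinyl group, which places chlorine cis to vinyl at the new quaternary carbon, and low-temperature O-silylation forestalls Darzens closure (tandem conjugate addition–aldol three-component coupling).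

Step 6
Reactants: 11 (2R,3S,4S,5R)-4-[(tert-butyldimethylsilyl)oxy]-2-chloro-5-methyl-2-{[(triethylsilyl)oxy]methyl}-3-vinylcyclohexan-1-one
Product: 13 1-[(1R,2R,3S,4R)-3-[(tert-butyldimethylsilyl)oxy]-4-methyl-1-{[(triethylsilyl)oxy]methyl}-2-vinylcyclopentyl]ethan-1-one, via magnesium chlorohydrinate 12 (not isolated)
Conditions: MeMgBr, toluene–Et2O, −78 → 0 °C; then 80 °C
Reagents that add atoms: methylmagnesium bromide, C[Mg]Br
Why: Grignard 1,2-addition gives the magnesium chlorohydrinate, in whose locked chair the equatorial C–Cl bond is antiperiplanar to the C1–C6 ring bond, so on warming that bond migrates with inversion as chloride leaves (Tiffeneau-type halohydrin semipinacol ring contraction), contracting the ring to the cyclopentane and leaving the extruded carbon as an acetyl group cis to the vinyl group at the quaternary carbon (either carbinol epimer converges).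

Step 7
Reactants: 13 1-[(1R,2R,3S,4R)-3-[(tert-butyldimethylsilyl)oxy]-4-methyl-1-{[(triethylsilyl)oxy]methyl}-2-vinylcyclopentyl]ethan-1-one
Product: 14 (1R,2S,3S,4R)-3-[(tert-butyldimethylsilyl)oxy]-4-methyl-1-{[(triethylsilyl)oxy]methyl}-2-vinylcyclopentyl acetate
Conditions: Me3SiOOSiMe3, TMSOTf (10 mol %), CH2Cl2, −30 → 0 °C
Reagents that add atoms: bis(trimethylsilyl) peroxide, C[Si](C)(C)OO[Si](C)(C)C
Why: Baeyer–Villiger oxidation via the silyl Criegee adduct: the quaternary ring carbon migrates in preference to methyl with retention, converting the acetyl group into the tertiary acetate, and the non-peracid oxidant does not epoxidise the vinyl group.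

Step 8
Reactants: 14 (1R,2S,3S,4R)-3-[(tert-butyldimethylsilyl)oxy]-4-methyl-1-{[(triethylsilyl)oxy]methyl}-2-vinylcyclopentyl acetate
Product: 15 (1R,2S,3S,4R)-3-[(tert-butyldimethylsilyl)oxy]-1-formyl-4-methyl-2-vinylcyclopentyl acetate
Conditions: (COCl)2, DMSO, CH2Cl2, −78 → −30 °C; Et3N, −78 → 0 °C
Reagents that add atoms: none
Why: Under Swern conditions the activated sulfonium species cleaves the primary triethylsilyl ether and oxidises it in situ (Swern oxidation of a primary silyl ether), while the secondary tert-butyldimethylsilyl ether and the tertiary acetate are inert and the quaternary α-carbon cannot epimerise.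

Step 9
Reactants: 16 (3-methylbut-2-en-1-yl)magnesium chloride
Product: 17 3,3-dimethylpent-4-en-2-one
Conditions: Ac2O (3 equiv), THF, −78 °C (Grignard added to the anhydride)
Reagents that add atoms: acetic anhydride, CC(=O)OC(C)=O
Why: Allylic Grignard reagents acylate through the γ-carbon (SE2' acylation with an anhydride at low temperature), giving the α,α-dimethyl β,γ-unsaturated methyl ketone without over-addition.

Step 10
Reactants: 17 3,3-dimethylpent-4-en-2-one; 18 vinyl bromide
Product: 19 (E)-3,3-dimethylhepta-4,6-dien-2-one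
Conditions: Pd(OAc)2 (5 mol %), P(o-tol)3 (10 mol %), Et3N, MeCN, 80 °C, sealed tube
Reagents that add atoms: none
Why: Mizoroki–Heck vinylation of the terminal alkene: insertion places palladium next to the quaternary carbon, so β-hydride elimination can only give the conjugated (E)-diene.

Step 11
Reactants: 15 (1R,2S,3S,4R)-3-[(tert-butyldimethylsilyl)oxy]-1-formyl-4-methyl-2-vinylcyclopentyl acetate; 19 (E)-3,3-dimethylhepta-4,6-dien-2-one
Product: 20 (1R,2S,3S,4R)-3-[(tert-butyldimethylsilyl)oxy]-1-[(1R,2R,3E)-1-hydroxy-2,5,5-trimethyl-6-oxohept-3-en-1-yl]-4-methyl-2-vinylcyclopentyl acetate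
Conditions: CrCl3 (10 mol %), chiral indane-fused bis(oxazoline) ligand (12 mol %, antipode chosen for Re-face delivery), Co(dmgH)2(py)Cl (5 mol %), 4CzIPN (2 mol %), Hantzsch ester (1.5 equiv), THF, blue LEDs, 20 °C
Reagents that add atoms: none
Why: Proposed new method: an enantioselective chromium-catalysed reductive diene–aldehyde coupling in which the photocatalyst/Hantzsch ester couple turns over a cobalt hydride that transfers a hydrogen atom to the unhindered diene terminus (making C20 a methyl group) and reduces trivalent to divalent chromium, which captures the allyl radical; the allylchromium, bound at the hindered C11 terminus, adds through its methyl-bearing γ-carbon in a chair Zimmerman–Traxler transition state to the Re face of the aldehyde selected by the chiral ligand, giving the anti (14R,13R) adduct with an E alkene and leaving the ketone of 19 untouched; the closest known reaction types are the photoredox/chromium (Nozaki–Hiyama-type) allylation of aldehydes with alkene- or diene-derived allyl radicals and cobalt-hydride hydrogen-atom transfer to 1,3-dienes, neither shown for a 1-tert-alkyl diene with an α-quaternary α-acyloxy aldehyde.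

Step 12
Reactants: 20 (1R,2S,3S,4R)-3-[(tert-butyldimethylsilyl)oxy]-1-[(1R,2R,3E)-1-hydroxy-2,5,5-trimethyl-6-oxohept-3-en-1-yl]-4-methyl-2-vinylcyclopentyl acetate
Product: 21 (1R,2R,3E)-1-[(1R,2S,3S,4R)-1-acetoxy-3-[(tert-butyldimethylsilyl)oxy]-4-methyl-2-vinylcyclopentyl]-2,5,5-trimethyl-6-oxohept-3-en-1-yl acetate
Conditions: Ac2O, DMAP (cat.), pyridine, 40 °C
Reagents that add atoms: acetic anhydride, CC(=O)OC(C)=O
Why: DMAP-catalysed acylation (Steglich-type acetylation) of the hindered secondary alcohol; should the neighbouring tertiary acetate have migrated, both hydroxyls are acetylated under these conditions and the same diacetate results.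

Step 13
Reactants: 21 (1R,2R,3E)-1-[(1R,2S,3S,4R)-1-acetoxy-3-[(tert-butyldimethylsilyl)oxy]-4-methyl-2-vinylcyclopentyl]-2,5,5-trimethyl-6-oxohept-3-en-1-yl acetate
Product: 23 (1R,2R,3E)-1-[(1R,2S,3S,4R)-1-acetoxy-3-(benzoyloxy)-4-methyl-2-vinylcyclopentyl]-2,5,5-trimethyl-6-oxohept-3-en-1-yl acetate, via C3 alcohol 22 (not isolated)
Conditions: HF·pyridine, THF, 0 °C → rt; volatiles removed; BzCl, DMAP (cat.), pyridine, 0 °C → rt
Reagents that add atoms: benzoyl chloride, O=C(Cl)c1ccccc1
Why: Fluoride-mediated desilylation followed by pyridine/DMAP benzoylation (nucleophilic acyl substitution at the acyl chloride) proceeds with retention at C3.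

Step 14
Reactants: 23 (1R,2R,3E)-1-[(1R,2S,3S,4R)-1-acetoxy-3-(benzoyloxy)-4-methyl-2-vinylcyclopentyl]-2,5,5-trimethyl-6-oxohept-3-en-1-yl acetate; 24 methacrolein
Product: 25 (1R,2R,3E)-1-[(1R,2S,3S,4R)-1-acetoxy-3-(benzoyloxy)-4-methyl-2-[(1E)-2-methyl-3-oxoprop-1-en-1-yl]cyclopentyl]-2,5,5-trimethyl-6-oxohept-3-en-1-yl acetate (target CNP0489076.2)
Conditions: second-generation Hoveyda–Grubbs catalyst (10 mol %), methacrolein (10 equiv), CH2Cl2, 40 °C
Reagents that add atoms: none
Why: Olefin cross-metathesis of the terminal vinyl group with excess methacrolein gives the thermodynamically favoured (E)-trisubstituted enal, while the hindered internal alkene flanked by a quaternary carbon does not engage the catalyst.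

**Compound list**

1 | (S)-5-methylcyclohex-2-en-1-one | O=C1C[C@@H](C)CC=C1 | starting material
2 | (R)-5-methylcyclohex-3-en-1-one | O=C1C[C@@H](C)C=CC1 | intermediate
3 | 3,4-epoxy-5-methylcyclohexan-1-one, oxirane trans to the methyl group (epoxy ketone) | O=C1C[C@@H](C)[C@@H]2O[C@@H]2C1 | intermediate
4 | (4S,5R)-4-hydroxy-5-methylcyclohex-2-en-1-one | O=C1C[C@@H](C)[C@H](O)C=C1 | intermediate
5 | (4S,5R)-4-[(tert-butyldimethylsilyl)oxy]-5-methylcyclohex-2-en-1-one | O=C1C[C@@H](C)[C@H](O[Si](C)(C)C(C)(C)C)C=C1 | intermediate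
6 | (4S,5R)-4-[(tert-butyldimethylsilyl)oxy]-2-chloro-5-methylcyclohex-2-en-1-one | O=C1C[C@@H](C)[C@H](O[Si](C)(C)C(C)(C)C)C=C1Cl | intermediate
7 | vinylmagnesium bromide | C=C[Mg]Br | starting material
8 | formaldehyde | C=O | starting material
9 | bromomagnesium 2-chloro enolate (vinyl cis to OTBS, trans to methyl) | Br[Mg]OC1=C(Cl)[C@@H](C=C)[C@@H](O[Si](C)(C)C(C)(C)C)[C@H](C)C1 | intermediate
10 | bromomagnesium alkoxide of the 2-chloro-2-(hydroxymethyl) ketone (magnesium aldolate) | O=C1C[C@@H](C)[C@H](O[Si](C)(C)C(C)(C)C)[C@H](C=C)[C@@]1(Cl)CO[Mg]Br | intermediate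
11 | (2R,3S,4S,5R)-4-[(tert-butyldimethylsilyl)oxy]-2-chloro-5-methyl-2-{[(triethylsilyl)oxy]methyl}-3-vinylcyclohexan-1-one | O=C1C[C@@H](C)[C@H](O[Si](C)(C)C(C)(C)C)[C@H](C=C)[C@@]1(Cl)CO[Si](CC)(CC)CC | intermediate
12 | bromomagnesium alkoxide of the 2-chloro-1-methylcyclohexanol (magnesium chlorohydrinate; methyl equatorial) | C[C@@]1(O[Mg]Br)C[C@@H](C)[C@H](O[Si](C)(C)C(C)(C)C)[C@H](C=C)[C@@]1(Cl)CO[Si](CC)(CC)CC | intermediate
13 | 1-[(1R,2R,3S,4R)-3-[(tert-butyldimethylsilyl)oxy]-4-methyl-1-{[(triethylsilyl)oxy]methyl}-2-vinylcyclopentyl]ethan-1-one | CC(=O)[C@]1(CO[Si](CC)(CC)CC)C[C@@H](C)[C@H](O[Si](C)(C)C(C)(C)C)[C@@H]1C=C | intermediate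
14 | (1R,2S,3S,4R)-3-[(tert-butyldimethylsilyl)oxy]-4-methyl-1-{[(triethylsilyl)oxy]methyl}-2-vinylcyclopentyl acetate | CC(=O)O[C@]1(CO[Si](CC)(CC)CC)C[C@@H](C)[C@H](O[Si](C)(C)C(C)(C)C)[C@@H]1C=C | intermediate
15 | (1R,2S,3S,4R)-3-[(tert-butyldimethylsilyl)oxy]-1-formyl-4-methyl-2-vinylcyclopentyl acetate | CC(=O)O[C@]1(C=O)C[C@@H](C)[C@H](O[Si](C)(C)C(C)(C)C)[C@@H]1C=C | intermediate
16 | (3-methylbut-2-en-1-yl)magnesium chloride | CC(C)=CC[Mg]Cl | starting material
17 | 3,3-dimethylpent-4-en-2-one | CC(=O)C(C)(C)C=C | intermediate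
18 | vinyl bromide | C=CBr | starting material
19 | (E)-3,3-dimethylhepta-4,6-dien-2-one | CC(=O)C(C)(C)/C=C/C=C | intermediate
20 | (1R,2S,3S,4R)-3-[(tert-butyldimethylsilyl)oxy]-1-[(1R,2R,3E)-1-hydroxy-2,5,5-trimethyl-6-oxohept-3-en-1-yl]-4-methyl-2-vinylcyclopentyl acetate | O[C@H]([C@H](C)/C=C/C(C)(C)C(C)=O)[C@@]1(OC(C)=O)C[C@@H](C)[C@H](O[Si](C)(C)C(C)(C)C)[C@@H]1C=C | intermediate
21 | (1R,2R,3E)-1-[(1R,2S,3S,4R)-1-acetoxy-3-[(tert-butyldimethylsilyl)oxy]-4-methyl-2-vinylcyclopentyl]-2,5,5-trimethyl-6-oxohept-3-en-1-yl acetate | CC(=O)O[C@H]([C@H](C)/C=C/C(C)(C)C(C)=O)[C@@]1(OC(C)=O)C[C@@H](C)[C@H](O[Si](C)(C)C(C)(C)C)[C@@H]1C=C | intermediate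
22 | (1R,2R,3E)-1-[(1R,2S,3S,4R)-1-acetoxy-3-hydroxy-4-methyl-2-vinylcyclopentyl]-2,5,5-trimethyl-6-oxohept-3-en-1-yl acetate | CC(=O)O[C@H]([C@H](C)/C=C/C(C)(C)C(C)=O)[C@@]1(OC(C)=O)C[C@@H](C)[C@H](O)[C@@H]1C=C | intermediate
23 | (1R,2R,3E)-1-[(1R,2S,3S,4R)-1-acetoxy-3-(benzoyloxy)-4-methyl-2-vinylcyclopentyl]-2,5,5-trimethyl-6-oxohept-3-en-1-yl acetate | CC(=O)O[C@H]([C@H](C)/C=C/C(C)(C)C(C)=O)[C@@]1(OC(C)=O)C[C@@H](C)[C@H](OC(=O)c2ccccc2)[C@@H]1C=C | intermediate
24 | methacrolein (2-methylprop-2-enal) | CC(=C)C=O | starting material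
25 | (1R,2R,3E)-1-[(1R,2S,3S,4R)-1-acetoxy-3-(benzoyloxy)-4-methyl-2-[(1E)-2-methyl-3-oxoprop-1-en-1-yl]cyclopentyl]-2,5,5-trimethyl-6-oxohept-3-en-1-yl acetate (CNP0489076.2) | CC(=O)O[C@H]([C@H](C)/C=C/C(C)(C)C(C)=O)[C@@]1(OC(C)=O)C[C@@H](C)[C@H](OC(=O)c2ccccc2)[C@@H]1/C=C(\C)C=O | target

**Step count**

Total steps: 14. Longest linear sequence: 12 (steps 1–8, then 11–14); steps 9–10 are the convergent diene branch.

**Three steps most likely to fail, with fallbacks**

Step 11 (the proposed new coupling). Risks are the site of allyl transfer from a 1,3-disubstituted allylchromium and catalyst control over the hindered α-acetoxy aldehyde. The fallback is the classical stoichiometric Nozaki–Hiyama allylation and sets out from diene 19. One equivalent of HBr (CH2Cl2, −78 °C) adds 1,2 to the diene to give the allylic bromide (E)-6-bromo-3,3-dimethylhept-4-en-2-one F9 (racemic). F9 and aldehyde 15 are then treated with CrCl2 (THF, 0 °C), which gives the anti, E-configured adducts under substrate control. Chromatographic separation from the C13/C14 diastereomer returns the route at 20.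

Step 5 (three-component coupling on the α-chloro enone). Risks are halogen loss from the enone, Darzens closure of the chloro aldolate, and the facial selectivity of the cuprate. The fallback avoids the chloride altogether, sets out from enone 5 and rejoins at 13:
- Conjugate addition of CH2=CHMgBr/CuBr·SMe2 to 5 and trapping with formaldehyde gives the hydroxymethyl ketone F1.
- MsCl/Et3N converts it into its mesylate F2 (not isolated), and DBU eliminates to the α-methylene ketone F3.
- MeLi/CeCl3 adds trans to the axial vinyl group to give the tertiary allylic alcohol F4.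
- VO(acac)2/tBuOOH epoxidises the exocyclic alkene syn to the hydroxyl, giving the spiro-epoxy alcohol F5.
- BF3·OEt2 (CH2Cl2, −78 °C) triggers the epoxy-alcohol semipinacol ring contraction (same migrating bond, same stereochemical outcome) to the hydroxy ketone F6.
- Et3SiCl/imidazole then gives 13.

Step 7 (Baeyer–Villiger on a hindered methyl ketone beside a vinyl group). Risks are a sluggish Criegee step and silyl-ether loss under the Lewis acid. The fallback sets out from 13 and masks the alkene. Br2 (CH2Cl2, −78 °C) gives the dibromide F7 (both CHBr epimers, which converge). Buffered CF3CO3H (Na2HPO4, CH2Cl2, 0 °C) then carries out the Baeyer–Villiger oxidation to the dibromo acetate F8. Zn/NH4Cl (EtOH) regenerates the vinyl group and returns the route at 14.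

**Further compounds**

F1 | step 5 | (2S,3R,4S,5R)-configured 4-[(tert-butyldimethylsilyl)oxy]-2-(hydroxymethyl)-5-methyl-3-vinylcyclohexan-1-one (hydroxymethyl trans to vinyl) | O=C1C[C@@H](C)[C@H](O[Si](C)(C)C(C)(C)C)[C@H](C=C)[C@H]1CO
F2 | step 5 | methanesulfonate of F1 | O=C1C[C@@H](C)[C@H](O[Si](C)(C)C(C)(C)C)[C@H](C=C)[C@H]1COS(C)(=O)=O
F3 | step 5 | 4-[(tert-butyldimethylsilyl)oxy]-5-methyl-2-methylidene-3-vinylcyclohexan-1-one (vinyl cis to OTBS, trans to methyl) | O=C1C[C@@H](C)[C@H](O[Si](C)(C)C(C)(C)C)[C@H](C=C)C1=C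
F4 | step 5 | 4-[(tert-butyldimethylsilyl)oxy]-1,5-dimethyl-2-methylidene-3-vinylcyclohexan-1-ol (hydroxyl cis to vinyl) | C[C@@]1(O)C[C@@H](C)[C@H](O[Si](C)(C)C(C)(C)C)[C@H](C=C)C1=C
F5 | step 5 | spiro-epoxy alcohol from F4 (oxirane oxygen cis to the hydroxyl and to vinyl) | C[C@@]1(O)C[C@@H](C)[C@H](O[Si](C)(C)C(C)(C)C)[C@H](C=C)[C@@]12CO2
F6 | step 5 | 1-[(1R,2R,3S,4R)-3-[(tert-butyldimethylsilyl)oxy]-1-(hydroxymethyl)-4-methyl-2-vinylcyclopentyl]ethan-1-one | CC(=O)[C@]1(CO)C[C@@H](C)[C@H](O[Si](C)(C)C(C)(C)C)[C@@H]1C=C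
F7 | step 7 | 1,2-dibromoethyl analogue of 13 (both CHBr epimers) | CC(=O)[C@]1(CO[Si](CC)(CC)CC)C[C@@H](C)[C@H](O[Si](C)(C)C(C)(C)C)[C@@H]1C(Br)CBr
F8 | step 7 | 1,2-dibromoethyl analogue of 14 (both CHBr epimers) | CC(=O)O[C@]1(CO[Si](CC)(CC)CC)C[C@@H](C)[C@H](O[Si](C)(C)C(C)(C)C)[C@@H]1C(Br)CBr
F9 | step 11 | (E)-6-bromo-3,3-dimethylhept-4-en-2-one (racemic) | CC(=O)C(C)(C)/C=C/C(C)Br
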